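## Retrosynthetic overview

1. Locants run from the acid carbon C1. The core is a 1,2-dioxolane (O–O–C3–C4–C5) with two quaternary carbons, and the C2–C1 arm on C3 lies on the same ring face as the methyl on C5. The route rests on this cis pair: the unit O–C1–C2 is first part of an oxetane on C3 (leaving group), then a strap to C5 (face marker for the methyl).
2. Endgame: C1 acid from the primary alcohol, C14=C15 by Horner–Wadsworth–Emmons olefination, and C5–CH3 by retentive opening of a bridged peroxyketal with AlMe3.
3. Key disconnection: the 2,6,7-trioxabicyclo[3.2.1]octane goes back to a β-oxetanyl ketone and H2O2 (bonds O–C3, O–C5 and C1O–C5).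
4. Keto-oxetane: the C4–C5 bond comes from a C5 dithiane anion and (R)-2-methylglycidyl tosylate, and C1 is then added by ylide ring expansion. The C5–C14 chain comes from (R)-citronellal and 5-bromopent-1-ene, joined at C10–C11.
5. Ring order: oxirane, relayed oxirane, oxetane, then dioxolane and oxane together in the key step, and last the opening of the oxane.

Key step: step 10

Assumption: target locants (C1 acid carbon, C3 and C5 dioxolane carbons, C7 side-chain stereocentre) are used for the matching atoms of all intermediates, and both chiral starting materials are used at commercial enantiomeric purity.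

## Route

Step 1
Reactants: 1 (R)-citronellal, (3R)-3,7-dimethyloct-6-enal
Product: 2 2-[(2R)-2,6-dimethylhept-5-en-1-yl]-1,3-dioxolane
Conditions: HOCH2CH2OH, PPTS (cat.), toluene, reflux, Dean–Stark
Reagents that add atoms: ethylene glycol, OCCO
Why: Acid-catalysed acetalisation with azeotropic water removal masks the future C5 aldehyde for ozonolysis and Grignard coupling, the weak pyridinium acid holds back the carbonyl-ene cyclisation of citronellal, and C7 is not touched.

Step 2
Reactants: 2 2-[(2R)-2,6-dimethylhept-5-en-1-yl]-1,3-dioxolane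
Product: 4 (4R)-5-(1,3-dioxolan-2-yl)-4-methylpentan-1-ol, via acetal aldehyde 3 (not isolated)
Conditions: O3, CH2Cl2–MeOH, −78 °C; then NaBH4, −78 → 0 °C
Reagents that add atoms: ozone, [O-][O+]=O
Why: Ozonolysis cleaves the trisubstituted alkene and the borohydride work-up reduces aldehyde 3 in the same flask to the C10 primary alcohol, the acetal being inert to both reagents at low temperature.

Step 3
Reactants: 4 (4R)-5-(1,3-dioxolan-2-yl)-4-methylpentan-1-ol
Product: 5 (4R)-5-(1,3-dioxolan-2-yl)-4-methylpentyl 4-methylbenzenesulfonate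
Conditions: TsCl, Et3N, DMAP (cat.), CH2Cl2, 0 °C → rt
Reagents that add atoms: 4-toluenesulfonyl chloride, Cc1ccc(cc1)S(=O)(=O)Cl
Why: Routine sulfonylation of a primary alcohol makes C10 the electrophile for the sp3–sp3 coupling.

Step 4
Reactants: 5 (4R)-5-(1,3-dioxolan-2-yl)-4-methylpentyl 4-methylbenzenesulfonate; 6 5-bromopent-1-ene
Product: 8 2-[(2R)-2-methyldec-9-en-1-yl]-1,3-dioxolane, via pent-4-enylmagnesium bromide 7 (not isolated)
Conditions: 6, Mg, THF, rt → 40 °C; then 5, Li2CuCl4 (cat.), THF, −20 °C → rt
Reagents that add atoms: none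
Why: The copper-catalysed Grignard–tosylate coupling (Schlosser–Fouquet type) joins C10 to C11 by displacement at a primary carbon, with the acetal, the vinyl group and the remote C7 centre as spectators.

Step 5
Reactants: 8 2-[(2R)-2-methyldec-9-en-1-yl]-1,3-dioxolane
Product: 9 2-[(2R)-2-methyldec-9-en-1-yl]-1,3-dithiane
Conditions: HS(CH2)3SH, BF3·OEt2, CH2Cl2, −20 → 0 °C
Reagents that add atoms: propane-1,3-dithiol, SCCCS
Why: Lewis acid transthioacetalisation converts the acetal directly into the 1,3-dithiane needed for Corey–Seebach umpolung at C5 and leaves the isolated vinyl group alone.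

Step 6
Reactants: 10 (S)-2-methylglycidol, [(2S)-2-methyloxiran-2-yl]methanol
Product: 11 [(2R)-2-methyloxiran-2-yl]methyl 4-methylbenzenesulfonate
Conditions: TsCl, Et3N, DMAP (cat.), CH2Cl2, 0 °C
Reagents that add atoms: 4-toluenesulfonyl chloride, Cc1ccc(cc1)S(=O)(=O)Cl
Why: Sulfonylation of the primary hydroxyl leaves the quaternary epoxide carbon (future C3) and its C–O bond intact, so only the CIP descriptor changes.

Step 7
Reactants: 9 2-[(2R)-2-methyldec-9-en-1-yl]-1,3-dithiane; 11 [(2R)-2-methyloxiran-2-yl]methyl 4-methylbenzenesulfonate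
Product: 14 2-[(2R)-2-methyldec-9-en-1-yl]-2-{[(2R)-2-methyloxiran-2-yl]methyl}-1,3-dithiane, via 2-lithiodithiane 12 (not isolated), via lithium alkoxide tosylate 13 (not isolated)
Conditions: 9, n-BuLi, THF, −25 °C; DMPU, then 11, −78 °C → rt
Reagents that add atoms: none
Why: In this Corey–Seebach alkylation carbanion 12 opens the epoxide at its unsubstituted CH2 (C4–C5 bond), and on warming the tertiary alkoxide of 13 displaces the neighbouring tosylate (3-exo-tet relay), so the C3–O bond and the C3 configuration pass unchanged into the new C3–C2 epoxide.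

Step 8
Reactants: 14 2-[(2R)-2-methyldec-9-en-1-yl]-2-{[(2R)-2-methyloxiran-2-yl]methyl}-1,3-dithiane
Product: 16 2-[(2R)-2-methyldec-9-en-1-yl]-2-{[(2S)-2-methyloxetan-2-yl]methyl}-1,3-dithiane, via sulfoxonium betaine 15 (not isolated)
Conditions: Me3S(O)I, KOt-Bu, t-BuOH, 50 °C
Reagents that add atoms: trimethylsulfoxonium iodide, C[S+](C)(C)=O.[I-]
Why: In this known epoxide-to-oxetane expansion the Corey–Chaykovsky sulfoxonium ylide attacks the epoxide CH2 (C2) and brings in C1, and the tertiary alkoxide of 15 expels DMSO (4-exo-tet) without breaking the C3–O bond.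

Step 9
Reactants: 16 2-[(2R)-2-methyldec-9-en-1-yl]-2-{[(2S)-2-methyloxetan-2-yl]methyl}-1,3-dithiane
Product: 17 (4R)-4-methyl-1-[(2S)-2-methyloxetan-2-yl]dodec-11-en-2-one
Conditions: MeI, CaCO3, MeCN–H2O, 40 °C
Reagents that add atoms: water, O
Why: In this alkylative dithiane hydrolysis S-methylation turns sulfur into a leaving group and water captures the thionium ion, while suspended CaCO3 takes up HI so that neither acid opening of the oxetane nor enolisation–elimination of the β-oxetanyl ketone is favoured, and the vinyl group is safe as it would not be with halonium reagents.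

Step 10
Reactants: 17 (4R)-4-methyl-1-[(2S)-2-methyloxetan-2-yl]dodec-11-en-2-one
Product: 20 (1R,5R)-5-methyl-1-[(2R)-2-methyldec-9-en-1-yl]-2,6,7-trioxabicyclo[3.2.1]octane, via C5 perhydrate 18 (not isolated), via dioxolan-3-ol 19 (not isolated)
Conditions: anhydrous H2O2 in Et2O (10 equiv), TMSOTf (0.2 equiv), Et2O, −78 → −20 °C
Reagents that add atoms: hydrogen peroxide, OO
Why: Proposed new method: H2O2 adds reversibly to the C5 carbonyl, and the outer oxygen of perhydrate 18 attacks the acid-activated oxetane at its tertiary carbon C3 from the side opposite the ring oxygen, a strain-driven 5-exo-tet closure that forms the O–C3 bond and the 1,2-dioxolane ring (O–O–C3–C4–C5) of 19. The acid then ionises the remaining C5–OH (or C5–OOH) of 19 to a peroxycarbenium ion, which the C1 hydroxyl just released from the oxetane captures in a 6-exo-trig closure that forms the C5–O–C1 ether and the oxane ring (O–C1–C2–C3–C4–C5), so both rings of the bicycle arise in one flask; perhydrolysis at C3 before carbonyl addition, or a C5 gem-dihydroperoxide, should drain into the same unstrained intramolecular ketal as the thermodynamic sink. The closest known reaction types are the Lewis acid catalysed perhydrolysis of 2,2-disubstituted oxetanes with inversion, the stereospecific 5-exo opening of oxetanes by tethered hydroperoxides, and the acid-catalysed condensation of 3-hydroperoxy alcohols with ketones to 1,2,4-trioxepanes; their merger on a β-oxetanyl ketone has not been described. C3 is set by one inversion of the centre carried from 10, and C5 is set by the bridge, because the three-atom O–C1–C2 strap can reach C5 only on the dioxolane face that carries C2. The step needs substitution at C3 to win over loss of a C4 proton with ring opening (enone formation) and over free ionisation at C3; the one-carbon tether that holds the perhydrate oxygen behind the C3–O bond, the large excess of H2O2 and the low temperature are meant to secure this, and the vinyl group is inert to H2O2 in the absence of a metal-oxo catalyst.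

Step 11
Reactants: 20 (1R,5R)-5-methyl-1-[(2R)-2-methyldec-9-en-1-yl]-2,6,7-trioxabicyclo[3.2.1]octane
Product: 23 2-{(3R,5R)-3,5-dimethyl-5-[(2R)-2-methyldec-9-en-1-yl]-1,2-dioxolan-3-yl}ethan-1-ol, via peroxycarbenium aluminate 21 (not isolated), via dimethylaluminium alkoxide 22 (not isolated)
Conditions: AlMe3 (3 equiv), toluene, −78 → −20 °C; aq. potassium sodium tartrate
Reagents that add atoms: trimethylaluminium, C[Al](C)C
Why: Proposed new method: AlMe3 should bind the more basic ether oxygen on C1 rather than a peroxide oxygen and, in a solvent that cannot separate ions, loosen the C5–O bond to contact ion pair 21, whose methyl-bearing aluminate stays tied through C1–C2 to the dioxolane face it has just left and hands a methyl group to C5 on that face (retention) before an outside reagent can reach the other face, giving 22 and after hydrolysis 23 with the C5 methyl cis to the hydroxyethyl arm; the closest known reaction types are the retentive alkylative cleavage of acetals and bridged bicyclic ketals by organoaluminium reagents, the Lewis acid substitution of 3-alkoxy-1,2-dioxolanes by carbon nucleophiles through peroxycarbenium ions, and AlMe3 substitutions at acetal centres of cyclic peroxides at low temperature in which the O–O bond survives.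

Step 12
Reactants: 23 2-{(3R,5R)-3,5-dimethyl-5-[(2R)-2-methyldec-9-en-1-yl]-1,2-dioxolan-3-yl}ethan-1-ol
Product: 25 (8R)-9-[(3R,5R)-5-(2-hydroxyethyl)-3,5-dimethyl-1,2-dioxolan-3-yl]-8-methylnonanal, via ozonide 24 (not isolated)
Conditions: O3, CH2Cl2, −78 °C; Me2S, −78 °C → rt
Reagents that add atoms: ozone, [O-][O+]=O
Why: In this ozonolysis with reductive work-up only the vinyl group reacts, and Me2S converts ozonide 24 into the C14 aldehyde without reducing the fully substituted dialkyl peroxide.

Step 13
Reactants: 25 (8R)-9-[(3R,5R)-5-(2-hydroxyethyl)-3,5-dimethyl-1,2-dioxolan-3-yl]-8-methylnonanal; 26 diethyl cinnamylphosphonate, diethyl [(2E)-3-phenylprop-2-en-1-yl]phosphonate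
Product: 28 2-{(3R,5R)-3,5-dimethyl-5-[(2R,9E,11E)-2-methyl-12-phenyldodeca-9,11-dien-1-yl]-1,2-dioxolan-3-yl}ethan-1-ol, via lithiated phosphonate 27 (not isolated)
Conditions: 26 (2.5 equiv), LiN(SiMe3)2 (2.4 equiv), THF–DMPU, −78 °C; then 25, −78 → 0 °C
Reagents that add atoms: none
Why: The Horner–Wadsworth–Emmons olefination with a semi-stabilised allylic phosphonate anion adds reversibly and should favour the E alkene at C14=C15 while the cinnamyl double bond keeps its geometry; the surplus anion covers the free hydroxyl, and the dioxolane has no C–H next to oxygen, so Kornblum–DeLaMare fragmentation is impossible.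

Step 14
Reactants: 28 2-{(3R,5R)-3,5-dimethyl-5-[(2R,9E,11E)-2-methyl-12-phenyldodeca-9,11-dien-1-yl]-1,2-dioxolan-3-yl}ethan-1-ol
Product: 29 2-{(3S,5R)-3,5-dimethyl-5-[(2R,9E,11E)-2-methyl-12-phenyldodeca-9,11-dien-1-yl]-1,2-dioxolan-3-yl}acetaldehyde
Conditions: Dess–Martin periodinane, NaHCO3, CH2Cl2, 0 °C → rt
Reagents that add atoms: none
Why: The buffered Dess–Martin oxidation stops at the aldehyde under near-neutral conditions that spare the diene and the peroxide and do not provoke β-elimination of the peroxide from the new aldehyde, which is carried on at once; the descriptor at C3 changes by priority only.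

Step 15
Reactants: 29 2-{(3S,5R)-3,5-dimethyl-5-[(2R,9E,11E)-2-methyl-12-phenyldodeca-9,11-dien-1-yl]-1,2-dioxolan-3-yl}acetaldehyde
Product: 30 2-{(3S,5R)-3,5-dimethyl-5-[(2R,9E,11E)-2-methyl-12-phenyldodeca-9,11-dien-1-yl]-1,2-dioxolan-3-yl}acetic acid (CNP0196394.4)
Conditions: NaClO2, NaH2PO4, 2-methylbut-2-ene (large excess), t-BuOH–H2O, 0 °C → rt
Reagents that add atoms: sodium chlorite, [Na+].[O-]Cl=O
Why: In the Pinnick oxidation chlorous acid converts the aldehyde into the acid in a mildly acidic buffer that avoids β-elimination, the excess alkene traps HOCl before it can reach the phenyldiene, and no stereocentre is touched.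

## Compound list

1 | (R)-citronellal | C[C@H](CCC=C(C)C)CC=O | starting material
2 | 2-[(2R)-2,6-dimethylhept-5-en-1-yl]-1,3-dioxolane | C[C@H](CCC=C(C)C)CC1OCCO1 | intermediate
3 | (4R)-5-(1,3-dioxolan-2-yl)-4-methylpentanal (not isolated) | C[C@H](CCC=O)CC1OCCO1 | intermediate
4 | (4R)-5-(1,3-dioxolan-2-yl)-4-methylpentan-1-ol | C[C@H](CCCO)CC1OCCO1 | intermediate
5 | (4R)-5-(1,3-dioxolan-2-yl)-4-methylpentyl 4-methylbenzenesulfonate | C[C@H](CCCOS(=O)(=O)c1ccc(C)cc1)CC1OCCO1 | intermediate
6 | 5-bromopent-1-ene | C=CCCCBr | starting material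
7 | pent-4-enylmagnesium bromide (not isolated) | C=CCCC[Mg]Br | intermediate
8 | 2-[(2R)-2-methyldec-9-en-1-yl]-1,3-dioxolane | C[C@H](CCCCCCC=C)CC1OCCO1 | intermediate
9 | 2-[(2R)-2-methyldec-9-en-1-yl]-1,3-dithiane | C[C@H](CCCCCCC=C)CC1SCCCS1 | intermediate
10 | (S)-2-methylglycidol | C[C@]1(CO)CO1 | starting material
11 | [(2R)-2-methyloxiran-2-yl]methyl 4-methylbenzenesulfonate | C[C@]1(COS(=O)(=O)c2ccc(C)cc2)CO1 | intermediate
12 | 2-lithio-2-[(2R)-2-methyldec-9-en-1-yl]-1,3-dithiane (not isolated) | C[C@H](CCCCCCC=C)CC1([Li])SCCCS1 | intermediate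
13 | lithium alkoxide of (2R)-2-hydroxy-2-methyl-3-{2-[(2R)-2-methyldec-9-en-1-yl]-1,3-dithian-2-yl}propyl tosylate (not isolated) | C[C@H](CCCCCCC=C)CC1(C[C@@](C)([O-])COS(=O)(=O)c2ccc(C)cc2)SCCCS1.[Li+] | intermediate
14 | 2-[(2R)-2-methyldec-9-en-1-yl]-2-{[(2R)-2-methyloxiran-2-yl]methyl}-1,3-dithiane | C[C@H](CCCCCCC=C)CC1(C[C@]2(C)CO2)SCCCS1 | intermediate
15 | alkoxide dimethylsulfoxonium betaine from ylide attack at C2 of 14, C3 as in 14 (not isolated) | C[C@H](CCCCCCC=C)CC1(C[C@@](C)([O-])CC[S+](C)(C)=O)SCCCS1 | intermediate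
16 | 2-[(2R)-2-methyldec-9-en-1-yl]-2-{[(2S)-2-methyloxetan-2-yl]methyl}-1,3-dithiane | C[C@H](CCCCCCC=C)CC1(C[C@]2(C)CCO2)SCCCS1 | intermediate
17 | (4R)-4-methyl-1-[(2S)-2-methyloxetan-2-yl]dodec-11-en-2-one | C[C@H](CCCCCCC=C)CC(=O)C[C@]1(C)CCO1 | intermediate
18 | C5 perhydrate of 17, 2-hydroperoxy-2-hydroxy form, C5 not fixed (not isolated) | C[C@H](CCCCCCC=C)CC(O)(OO)C[C@]1(C)CCO1 | intermediate
19 | (5R)-5-(2-hydroxyethyl)-5-methyl-3-[(2R)-2-methyldec-9-en-1-yl]-1,2-dioxolan-3-ol, hemiketal carbon not fixed (not isolated) | C[C@H](CCCCCCC=C)CC1(O)C[C@@](C)(CCO)OO1 | intermediate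
20 | (1R,5R)-5-methyl-1-[(2R)-2-methyldec-9-en-1-yl]-2,6,7-trioxabicyclo[3.2.1]octane | C[C@H](CCCCCCC=C)C[C@@]12C[C@@](C)(CCO1)OO2 | intermediate
21 | peroxycarbenium ion at C5 with tethered trimethylaluminate on the C1 oxygen (not isolated) | C[C@H](CCCCCCC=C)CC1=[O+]O[C@](C)(CCO[Al-](C)(C)C)C1 | intermediate
22 | dimethylaluminium alkoxide of 23 (not isolated) | C[C@H](CCCCCCC=C)C[C@]1(C)C[C@@](C)(CCO[Al](C)C)OO1 | intermediate
23 | 2-{(3R,5R)-3,5-dimethyl-5-[(2R)-2-methyldec-9-en-1-yl]-1,2-dioxolan-3-yl}ethan-1-ol | C[C@H](CCCCCCC=C)C[C@]1(C)C[C@@](C)(CCO)OO1 | intermediate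
24 | 1,2,4-trioxolane (ozonide) of the vinyl group of 23, ozonide carbon not fixed (not isolated) | C[C@H](CCCCCCC1OCOO1)C[C@]1(C)C[C@@](C)(CCO)OO1 | intermediate
25 | (8R)-9-[(3R,5R)-5-(2-hydroxyethyl)-3,5-dimethyl-1,2-dioxolan-3-yl]-8-methylnonanal | C[C@H](CCCCCCC=O)C[C@]1(C)C[C@@](C)(CCO)OO1 | intermediate
26 | diethyl cinnamylphosphonate | CCOP(=O)(C/C=C/c1ccccc1)OCC | starting material
27 | lithiated diethyl cinnamylphosphonate (not isolated) | CCOP(=O)([CH-]/C=C/c1ccccc1)OCC.[Li+] | intermediate
28 | 2-{(3R,5R)-3,5-dimethyl-5-[(2R,9E,11E)-2-methyl-12-phenyldodeca-9,11-dien-1-yl]-1,2-dioxolan-3-yl}ethan-1-ol | C[C@H](CCCCCC/C=C/C=C/c1ccccc1)C[C@]1(C)C[C@@](C)(CCO)OO1 | intermediate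
29 | 2-{(3S,5R)-3,5-dimethyl-5-[(2R,9E,11E)-2-methyl-12-phenyldodeca-9,11-dien-1-yl]-1,2-dioxolan-3-yl}acetaldehyde | C[C@H](CCCCCC/C=C/C=C/c1ccccc1)C[C@]1(C)C[C@@](C)(CC=O)OO1 | intermediate
30 | 2-{(3S,5R)-3,5-dimethyl-5-[(2R,9E,11E)-2-methyl-12-phenyldodeca-9,11-dien-1-yl]-1,2-dioxolan-3-yl}acetic acid | C[C@H](CCCCCC/C=C/C=C/c1ccccc1)C[C@]1(C)C[C@@](C)(CC(=O)O)OO1 | target

## Step count

- Total step count: 15.
- Longest linear sequence: 14 steps (steps 1–5 and 7–15, from 1 to 30). Step 6 is the only side branch.

## Steps most likely to fail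

**1. Step 10.**
Three processes may outpace the intramolecular capture:
- enolisation toward C4 followed by ring-opening elimination of the oxetane;
- ionisation at C3 with erosion of configuration;
- oligomeric perketal formation at the carbonyl.

The fallback uses known chemistry only. It sets out from 17 and comes back at 23, so steps 10 and 11 are both bypassed, and the carbonyl is removed before any acid meets the oxetane. Non-basic Petasis methylenation (Cp2Ti(CH3)2, toluene, 65 °C) should give the methylene oxetane F1. Mukaiyama–Isayama peroxidation (Co(acac)2 cat., O2, Et3SiH as limiting reagent, so that the more reactive 1,1-disubstituted alkene is taken before the vinyl end) should give the tertiary triethylsilyl peroxide F2 as both C5 epimers. HF in aqueous MeCN frees the hydroperoxide F3. Catalytic TMSOTf then closes F3 by the known stereospecific 5-exo opening of the oxetane at C3, giving 23 together with its C5 epimer F4, which is removed by chromatography. The price is that C5 is no longer controlled.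

**2. Step 11.**
Three processes may intervene:
- attack of the aluminium reagent on the O–O bond;
- ionisation of the C5–OO bond in place of the C5–O ether bond;
- methyl delivery from outside the ion pair, with poor facial selectivity.

The fallback uses known chemistry only, sets out from 17 and comes back at 23. The C5 methyl carbon enters as a methylene group and the ring is closed from the C3 side. The methylene oxetane F1, made as in the first fallback, undergoes the known intermolecular perhydrolysis (H2O2 in Et2O, TMSOTf cat., low temperature) with inversion at C3 to the homoallylic hydroperoxy alcohol F5. Cycloperoxymercuration with Hg(OAc)2 in CH2Cl2 (5-exo, Markovnikov, favoured over the vinyl end by intramolecularity) gives the acetoxymercuriomethyl dioxolane F6. Alkaline NaBH4 replaces mercury by hydrogen and gives 23 with its C5 epimer F4, again separated by chromatography.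

**3. Step 7.**
Direct displacement of the sulfonate may compete with epoxide opening, and the two paths deliver opposite configurations at C3. A second carbanion may also add to the relayed epoxide.

The fallback sets out from 9 and 10 and comes back at 14, and it separates the two events. Silylation of 10 (TBSCl, imidazole, DMF) gives the silyl ether F7, whose only electrophilic site is the epoxide CH2. Carbanion 12, made from 9 as in step 7, opens it to the tertiary alcohol F8. Bu4NF gives the diol F9. Selective tosylation of the primary hydroxyl (TsCl, pyridine, 0 °C) gives the monotosylate F10, and K2CO3 in MeOH closes it to 14 with the C3–O bond untouched.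

## Further compounds

F1 | step 10 | (2R)-2-methyl-2-[(4R)-4-methyl-2-methylidenedodec-11-en-1-yl]oxetane (oxetane centre spatially as in 17) | C[C@H](CCCCCCC=C)CC(=C)C[C@]1(C)CCO1
F2 | step 10 | C5 tertiary triethylsilyl peroxide of the oxetane, both C5 epimers | C[C@H](CCCCCCC=C)CC(C)(OO[Si](CC)(CC)CC)C[C@]1(C)CCO1
F3 | step 10 | C5 tertiary hydroperoxide of the oxetane, both C5 epimers | C[C@H](CCCCCCC=C)CC(C)(OO)C[C@]1(C)CCO1
F4 | step 10 | 2-{(3R,5S)-3,5-dimethyl-5-[(2R)-2-methyldec-9-en-1-yl]-1,2-dioxolan-3-yl}ethan-1-ol (C5 epimer of 23) | C[C@H](CCCCCCC=C)C[C@@]1(C)C[C@@](C)(CCO)OO1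
F5 | step 11 | (3S,7R)-3-hydroperoxy-3,7-dimethyl-5-methylidenepentadec-14-en-1-ol | C[C@H](CCCCCCC=C)CC(=C)C[C@@](C)(CCO)OO
F6 | step 11 | 5-(acetoxymercuriomethyl) dioxolane ethanol, both C5 epimers | C[C@H](CCCCCCC=C)CC1(C[Hg]OC(C)=O)C[C@@](C)(CCO)OO1
F7 | step 7 | tert-butyl(dimethyl){[(2R)-2-methyloxiran-2-yl]methoxy}silane | C[C@]1(CO[Si](C)(C)C(C)(C)C)CO1
F8 | step 7 | tertiary alcohol from opening of F7 by 12, C3 as in 13 | C[C@H](CCCCCCC=C)CC1(C[C@@](C)(O)CO[Si](C)(C)C(C)(C)C)SCCCS1
F9 | step 7 | C2,C3 diol of the dithiane | C[C@H](CCCCCCC=C)CC1(C[C@@](C)(O)CO)SCCCS1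
F10 | step 7 | primary monotosylate of F9 | C[C@H](CCCCCCC=C)CC1(C[C@@](C)(O)COS(=O)(=O)c2ccc(C)cc2)SCCCS1
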